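**Plan**

1. Retrosynthesis: the three acetates and the methyl ester go back to hydroxyls held as acetonide and silyl ether and to a tert-butyl ester, and the ring is then cut at C10=C11. This cut is possible because C10(Cl)=C11 of the cyclopentenone (ring C8–C12) lies between the C9 oxygen and the tertiary C12 carbinol, so the ring is what closure of a 1,6-diene made of a C12 vinyl carbinol and a C9 2-chloroallylic alcohol delivers.
2. Further cuts: C9–C10 (1-chlorovinyl anion on a C9 aldehyde), C11=CH2 (lactol methylenation, revealing a γ-lactone O7–C11), C12–O and C12–C13 (enolate hydroxylation and allylation), C8–C9 (conjugate addition to a C7 butenolide), C8–C12 (selenoacetate on a C7–C8 epoxide) and C3–C4 (Wittig), back to D-xylose.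
3. Forward order: C1–C8 chain from D-xylose, then the butenolide (the only temporary ring apart from the acetonide), one-flask union with 1,3-dithiane (C9) and the Z,Z-octadienyl bromide (C13–C20), C12 hydroxylation, opening of the lactone to the vinyl carbinol, chlorovinyl addition, and last the closure of the single carbocycle by metathesis; oxidation, deprotection and acetylation finish.
4. Stereochemistry: C5, C6, C7 are C2, C3, C4 of D-xylose; C8 comes from conjugate addition anti to the C7 substituent; C12 from hydroxylation of the lactone enolate anti to the C8 substituent; both Z-olefins from Lindlar hydrogenation; C9 forms unselectively and ends trigonal.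

Key step: step 21

Remark: atom labels follow the prostanoid numbering of the target (C1 ester carbon, ring C8–C12, C20 terminal methyl). The C1 carboxyl is carried as its tert-butyl ester until step 23, and C9 is carried as an epimer mixture in 32 and 33 because both epimers converge on the ketone.

**Route**

Step 1
Reactants: 1 D-xylose
Product: 2 D-xylose diethyl dithioacetal
Conditions: EtSH, conc. HCl, 0 °C
Reagents that add atoms: ethanethiol, CCS
Why: Acid-catalysed dithioacetalisation traps the aldose in its open-chain form without touching C2–C4 of the sugar, which become C5–C7 of the target.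

Step 2
Reactants: 2 D-xylose diethyl dithioacetal
Product: 3 bis-acetonide dithioacetal
Conditions: 2,2-dimethoxypropane, TsOH (cat.), DMF, rt
Reagents that add atoms: 2,2-dimethoxypropane, COC(C)(C)OC
Why: Acid-catalysed transacetalisation should give the two dioxolanes across O2/O3 (trans ring on the threo diol, target O5/O6) and O4/O5 (terminal, target O7/O8), the usual protection pattern of acyclic xylose dithioacetals.

Step 3
Reactants: 3 bis-acetonide dithioacetal
Product: 4 bis-acetonide aldehyde
Conditions: I2, NaHCO3, acetone/H2O, 0 °C to rt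
Reagents that add atoms: water, O
Why: Oxidative dithioacetal hydrolysis (S-iodination, then hydrolysis) frees the aldehyde under buffered conditions that spare both acetonides and the α-alkoxy stereocentre.

Step 4
Reactants: 4 bis-acetonide aldehyde; 5 (2-carboxyethyl)triphenylphosphonium bromide
Product: 6 (Z)-alkenoic acid
Conditions: 5, NaN(SiMe3)2 (2 equiv per 5), THF, −78 to 0 °C; then 4, −78 °C to rt; citric acid work-up
Reagents that add atoms: none
Why: Wittig olefination with the carboxylate-bearing non-stabilised ylide (the carboxylate form suppresses β-elimination of the phosphine) attaches C1–C3, and the olefin geometry does not matter because the double bond is hydrogenated next.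

Step 5
Reactants: 6 (Z)-alkenoic acid
Product: 7 saturated acid
Conditions: H2 (1 atm), Pd/C, EtOAc, rt
Reagents that add atoms: none
Why: Heterogeneous catalytic hydrogenation saturates the isolated C3=C4 olefin and cannot touch the acetonides.

Step 6
Reactants: 7 saturated acid
Product: 8 tert-butyl ester
Conditions: tert-butyl 2,2,2-trichloroacetimidate, CH2Cl2/cyclohexane, rt
Reagents that add atoms: tert-butyl 2,2,2-trichloroacetimidate, CC(C)(C)OC(=N)C(Cl)(Cl)Cl
Why: Imidate esterification (the acid itself protonates the imidate, tert-butyl transfer) needs no added acid, and the tert-butyl ester is chosen because it should survive the carbanion, enolate, hydride, ylide and organolithium steps that follow.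

Step 7
Reactants: 8 tert-butyl ester
Product: 9 terminal 7,8-diol
Conditions: AcOH/H2O (4:1), rt
Reagents that add atoms: none
Why: Selective acetal hydrolysis, since the terminal dioxolane with its primary oxygen hydrolyses faster than the internal trans-dioxolane and the tert-butyl ester tolerates aqueous acetic acid.

Step 8
Reactants: 9 terminal 7,8-diol
Product: 11 terminal epoxide, via primary tosylate 10 (not isolated)
Conditions: NaH, 1-(p-tolylsulfonyl)imidazole, THF, 0 °C to rt
Reagents that add atoms: none
Why: Selective sulfonylation of the primary alkoxide followed by intramolecular Williamson displacement by the C7 alkoxide closes the epoxide, and because the C7–O bond is never broken C7 keeps its configuration.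

Step 9
Reactants: 11 terminal epoxide; 12 (phenylseleno)acetic acid
Product: 14 α-phenylseleno γ-lactone, via hydroxy acid 13 (not isolated)
Conditions: 12, LiN(i-Pr)2 (2 equiv per 12), THF, −78 to 0 °C; then 11, 0 °C to rt; then AcOH, 60 °C
Reagents that add atoms: none
Why: The carboxylic acid dianion opens the epoxide by SN2 attack at the unhindered terminal carbon C8, and acidification lactonises the γ-hydroxy acid onto O7, which adds C12 and C11 with C7 unchanged.

Step 10
Reactants: 14 α-phenylseleno γ-lactone
Product: 16 butenolide, via selenoxide 15 (not isolated)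
Conditions: 30% H2O2, THF, 0 °C to rt
Reagents that add atoms: none
Why: Selenide oxidation and spontaneous selenoxide syn-elimination toward the ring CH2 (C8) give the endocyclic C8=C12 olefin of the 2(5H)-furanone.

Step 11
Reactants: 17 1-bromopent-2-yne; 18 prop-2-yn-1-ol
Product: 19 octa-2,5-diyn-1-ol
Conditions: CuI, NaI, K2CO3, DMF, rt
Reagents that add atoms: none
Why: Copper-mediated coupling of a terminal alkyne with a propargylic bromide is the standard entry to skipped diynes and supplies the C13–C20 chain.

Step 12
Reactants: 19 octa-2,5-diyn-1-ol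
Product: 20 (2Z,5Z)-octa-2,5-dien-1-ol
Conditions: H2 (1 atm), Pd/CaCO3 poisoned with Pb(OAc)2 (Lindlar catalyst), quinoline, EtOAc, rt
Reagents that add atoms: none
Why: Lindlar semi-hydrogenation delivers hydrogen syn to each alkyne and stops at the alkene, which sets the C14=C15 and C17=C18 Z-olefins.

Step 13
Reactants: 20 (2Z,5Z)-octa-2,5-dien-1-ol
Product: 21 (2Z,5Z)-1-bromoocta-2,5-diene
Conditions: CBr4, PPh3, CH2Cl2, 0 °C
Reagents that add atoms: carbon tetrabromide, BrC(Br)(Br)Br
Why: Appel bromination converts the primary allylic alcohol by SN2 at CH2 under neutral conditions, so both Z-olefins are kept.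

Step 14
Reactants: 16 butenolide; 22 1,3-dithiane; 21 (2Z,5Z)-1-bromoocta-2,5-diene
Product: 24 trans-trans dithianyl dienyl lactone, via lithium enolate 23 (not isolated)
Conditions: 22, n-BuLi, THF, −30 °C; HMPA, then 16, −78 °C; then 21, −78 to −40 °C
Reagents that add atoms: none
Why: Michael addition of the sulfur-stabilised carbanion (HMPA favours 1,4-attack) occurs on the butenolide face opposite the C7 side chain and sets C8, and the lithium enolate is then alkylated by the allylic bromide opposite the new C8 substituent (tandem conjugate addition–enolate alkylation).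

Step 15
Reactants: 24 trans-trans dithianyl dienyl lactone
Product: 26 tertiary α-hydroxy lactone, via potassium enolate 25 (not isolated)
Conditions: KN(SiMe3)2, THF, −78 °C; 2-(phenylsulfonyl)-3-phenyloxaziridine, −78 °C; AcOH quench at −78 °C
Reagents that add atoms: 2-(phenylsulfonyl)-3-phenyloxaziridine, O=S(=O)(N1OC1c1ccccc1)c1ccccc1
Why: Enolate hydroxylation with an N-sulfonyloxaziridine, in which the planar lactone enolate (the most acidic C–H of 24) is oxidised on the face opposite the adjacent C8 dithianyl group, so the hydroxyl ends trans and the dienyl chain cis to C9, which is the C12 configuration of the target; the cold quench limits sulfur oxidation.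

Step 16
Reactants: 26 tertiary α-hydroxy lactone
Product: 27 lactol
Conditions: i-Bu2AlH (2.5 equiv), CH2Cl2, −78 °C; aq. KNaC4H4O6 (potassium sodium tartrate) work-up
Reagents that add atoms: none
Why: Partial reduction of the γ-lactone by the aluminium hydride stops at the tetrahedral aluminate at −78 °C (the first equivalent is taken by the C12 hydroxyl), while the hindered tert-butyl ester is reduced much more slowly.

Step 17
Reactants: 27 lactol
Product: 28 vinyl carbinol diol
Conditions: Ph3PCH3Br, KOt-Bu, THF, 0 °C to rt
Reagents that add atoms: methyltriphenylphosphonium bromide, C[P+](c1ccccc1)(c1ccccc1)c1ccccc1.[Br-]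
Why: Wittig methylenation of the hydroxy-aldehyde tautomer of the lactol turns C11 into the terminal vinyl group and liberates O7–H, and C12, being fully substituted, cannot epimerise.

Step 18
Reactants: 28 vinyl carbinol diol
Product: 29 C7 silyl ether
Conditions: TBSOTf (1.1 equiv), 2,6-lutidine, CH2Cl2, −78 °C
Reagents that add atoms: tert-butyldimethylsilyl trifluoromethanesulfonate, CC(C)(C)[Si](C)(C)OS(=O)(=O)C(F)(F)F
Why: Silyl triflate silylation at low temperature should take the secondary C7 hydroxyl and leave the far more hindered tertiary allylic C12 hydroxyl free.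

Step 19
Reactants: 29 C7 silyl ether
Product: 30 C9 aldehyde
Conditions: MeI, CaCO3, MeCN/H2O (9:1), 45 °C
Reagents that add atoms: water, O
Why: Alkylative dithiane hydrolysis (S-methylation, then hydrolysis of the sulfonium) runs under buffered, non-oxidising conditions that leave the olefins, silyl ether, acetonide and ester alone.

Step 20
Reactants: 30 C9 aldehyde; 31 vinyl chloride
Product: 32 chloro-diene diol (C9 epimers)
Conditions: 31, sec-BuLi, THF/Et2O/pentane, −110 °C; then 30, −110 to −90 °C; AcOH quench
Reagents that add atoms: none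
Why: α-Lithiation of vinyl chloride gives 1-chlorovinyllithium, which adds 1,2 to the aldehyde faster than it decomposes or attacks the tert-butyl ester at this temperature (one equivalent is consumed by the C12 hydroxyl), and the unselective formation of C9 is harmless because C9 becomes the ketone.

Step 21
Reactants: 32 chloro-diene diol (C9 epimers)
Product: 33 chlorocyclopentene diol (C9 epimers)
Conditions: RuCl2(=CHPh)(H2IMes)(PCy3) (second-generation Grubbs catalyst, 10 mol%), 1,4-benzoquinone (10 mol%), benzene (2 mM), 65 °C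
Reagents that add atoms: none
Why: The catalyst should initiate at the terminal vinyl group on C12, the only unhindered monosubstituted olefin, to give a ruthenium alkylidene at C11; intramolecular [2+2] addition of this alkylidene to the C10 chlorovinyl group and cycloreversion of the ruthenacyclobutane form C10=C11 and pass the methylidene on, ethylene being the only by-product. The closest known reaction type is ring-closing metathesis of 2-chloro-1,6-dienes to 1-chlorocyclopentenes with second-generation ruthenium carbenes at 60–80 °C. The one ring formed, the five-membered carbocycle C8–C9–C10–C11–C12, closes by olefin–olefin metathesis of a 1,6-diene with ruthenium departing on the chloro-olefin CH2, so chlorine stays on C10 and no chlorocarbene complex needs to form. No stereocentre is created, C8 and C12 are spectators and both C9 epimers should cyclise. The step needs five-ring closure to outpace seven-ring closure of the C11 alkylidene onto C17=C18 and cross-metathesis of the Z-olefins; the fully substituted C12 and branched C8 hold the two reacting olefins gauche, the free C12 hydroxyl should speed loading on its own vinyl group, and high dilution with benzoquinone suppresses oligomerisation and olefin isomerisation.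

Step 22
Reactants: 33 chlorocyclopentene diol (C9 epimers)
Product: 34 chloroenone
Conditions: Dess–Martin periodinane, pyridine, CH2Cl2, 0 °C to rt
Reagents that add atoms: none
Why: Dess–Martin oxidation converts the secondary allylic C9 alcohol of both epimers into the enone, while the tertiary C12 alcohol cannot be oxidised and, unlike with chromium oxidants, is not transposed.

Step 23
Reactants: 34 chloroenone
Product: 35 triol methyl ester
Conditions: HCl (1.25 M in MeOH), 0 °C to rt; solid NaHCO3 before concentration
Reagents that add atoms: methanol, CO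
Why: Acid-catalysed methanolysis removes the silyl ether, transacetalises the acetonide and exchanges the tert-butyl for the methyl ester in one operation, and methanol as solvent keeps the 5-hydroxy ester open instead of letting it close to the δ-lactone.

Step 24
Reactants: 35 triol methyl ester
Product: 36 CNP0277476.1
Conditions: Ac2O, pyridine, CH2Cl2, 0 °C to rt
Reagents that add atoms: acetic anhydride, CC(=O)OC(C)=O
Why: Pyridine-mediated acetylation esterifies the three secondary hydroxyls at C5, C6 and C7, whereas the tertiary C12 hydroxyl is not acylated without a nucleophilic catalyst and the mild base should not eliminate the C7 acetate.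

**Compound list**

1 | D-xylose (open-chain form) | O=C[C@H](O)[C@@H](O)[C@H](O)CO | starting material
2 | D-xylose diethyl dithioacetal | CCSC(SCC)[C@H](O)[C@@H](O)[C@H](O)CO | intermediate
3 | 2,3:4,5-di-O-isopropylidene-D-xylose diethyl dithioacetal | CCSC(SCC)[C@H](OC1(C)C)[C@@H](O1)[C@H]1COC(C)(C)O1 | intermediate
4 | 2,3:4,5-di-O-isopropylidene-aldehydo-D-xylose | O=C[C@H](OC1(C)C)[C@@H](O1)[C@H]1COC(C)(C)O1 | intermediate
5 | (2-carboxyethyl)triphenylphosphonium bromide | OC(=O)CC[P+](c1ccccc1)(c1ccccc1)c1ccccc1.[Br-] | starting material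
6 | (3Z)-2,3,4-trideoxy-5,6:7,8-di-O-isopropylidene-D-xylo-oct-3-enonic acid | OC(=O)C/C=C\[C@H](OC1(C)C)[C@@H](O1)[C@H]1COC(C)(C)O1 | intermediate
7 | 2,3,4-trideoxy-5,6:7,8-di-O-isopropylidene-D-xylo-octonic acid | OC(=O)CCC[C@H](OC1(C)C)[C@@H](O1)[C@H]1COC(C)(C)O1 | intermediate
8 | tert-butyl 2,3,4-trideoxy-5,6:7,8-di-O-isopropylidene-D-xylo-octonate | CC(C)(C)OC(=O)CCC[C@H](OC1(C)C)[C@@H](O1)[C@H]1COC(C)(C)O1 | intermediate
9 | tert-butyl 2,3,4-trideoxy-5,6-O-isopropylidene-D-xylo-octonate (free 7,8-diol) | CC(C)(C)OC(=O)CCC[C@H](OC1(C)C)[C@@H](O1)[C@H](O)CO | intermediate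
10 | tert-butyl 2,3,4-trideoxy-5,6-O-isopropylidene-8-O-(p-tolylsulfonyl)-D-xylo-octonate | CC(C)(C)OC(=O)CCC[C@H](OC1(C)C)[C@@H](O1)[C@H](O)COS(=O)(=O)c1ccc(C)cc1 | intermediate
11 | tert-butyl 7,8-anhydro-2,3,4-trideoxy-5,6-O-isopropylidene-D-xylo-octonate (terminal epoxide, C7 retained) | CC(C)(C)OC(=O)CCC[C@H](OC1(C)C)[C@@H](O1)[C@H]1CO1 | intermediate
12 | (phenylseleno)acetic acid | OC(=O)C[Se]c1ccccc1 | starting material
13 | γ-hydroxy α-(phenylseleno) acid (C7–OH, C11 carboxyl, C12 epimers; chain and acetonide as in 11) | CC(C)(C)OC(=O)CCC[C@H](OC1(C)C)[C@@H](O1)[C@H](O)CC([Se]c1ccccc1)C(O)=O | intermediate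
14 | α-(phenylseleno)-γ-lactone (ring O7–C7–C8–C12–C11, C12 epimers) | CC(C)(C)OC(=O)CCC[C@H](OC1(C)C)[C@@H](O1)[C@H]1CC([Se]c2ccccc2)C(=O)O1 | intermediate
15 | selenoxide of 14 | CC(C)(C)OC(=O)CCC[C@H](OC1(C)C)[C@@H](O1)[C@H]1CC([Se](=O)c2ccccc2)C(=O)O1 | intermediate
16 | tert-butyl 4-{(4S,5R)-2,2-dimethyl-5-[(2R)-5-oxo-2,5-dihydrofuran-2-yl]-1,3-dioxolan-4-yl}butanoate (butenolide; O7 ring oxygen, C11 carbonyl, C8=C12) | CC(C)(C)OC(=O)CCC[C@H](OC1(C)C)[C@@H](O1)[C@H]1C=CC(=O)O1 | intermediate
17 | 1-bromopent-2-yne | CCC#CCBr | starting material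
18 | prop-2-yn-1-ol | C#CCO | starting material
19 | octa-2,5-diyn-1-ol | CCC#CCC#CCO | intermediate
20 | (2Z,5Z)-octa-2,5-dien-1-ol | CC/C=C\C/C=C\CO | intermediate
21 | (2Z,5Z)-1-bromoocta-2,5-diene | CC/C=C\C/C=C\CBr | intermediate
22 | 1,3-dithiane | C1CSCSC1 | starting material
23 | lithium enolate of the C8-dithianyl lactone (dithianyl trans to the C7 side chain) | CC(C)(C)OC(=O)CCC[C@H](OC1(C)C)[C@@H](O1)[C@H]1[C@H](C2SCCCS2)C=C(O[Li])O1 | intermediate
24 | γ-lactone with 1,3-dithian-2-yl on C8 and (2Z,5Z)-octa-2,5-dienyl on C12; C7/C8 trans, C8/C12 trans; side chain as in 16 | CC(C)(C)OC(=O)CCC[C@H](OC1(C)C)[C@@H](O1)[C@H]1[C@H](C2SCCCS2)[C@@H](C/C=C\C/C=C\CC)C(=O)O1 | intermediate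
25 | potassium enolate of 24 | CC(C)(C)OC(=O)CCC[C@H](OC1(C)C)[C@@H](O1)[C@H]1[C@H](C2SCCCS2)C(C/C=C\C/C=C\CC)=C(O[K])O1 | intermediate
26 | tertiary α-hydroxy lactone: C12–OH trans to the C8 dithianyl group, octadienyl chain cis to it | CC(C)(C)OC(=O)CCC[C@H](OC1(C)C)[C@@H](O1)[C@H]1[C@H](C2SCCCS2)[C@](O)(C/C=C\C/C=C\CC)C(=O)O1 | intermediate
27 | lactol of 26 (C11 hemiacetal, anomer mixture) | CC(C)(C)OC(=O)CCC[C@H](OC1(C)C)[C@@H](O1)[C@H]1[C@H](C2SCCCS2)[C@](O)(C/C=C\C/C=C\CC)C(O)O1 | intermediate
28 | open-chain diol: tert-butyl ester, 5,6-acetonide, free C7–OH, 1,3-dithian-2-yl on C8, tertiary C12–OH bearing vinyl (C11) and the (2Z,5Z)-octadienyl chain | CC(C)(C)OC(=O)CCC[C@H](OC1(C)C)[C@@H](O1)[C@H](O)[C@H](C1SCCCS1)[C@](O)(C/C=C\C/C=C\CC)C=C | intermediate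
29 | 7-O-tert-butyldimethylsilyl ether of 28 | CC(C)(C)OC(=O)CCC[C@H](OC1(C)C)[C@@H](O1)[C@H](O[Si](C)(C)C(C)(C)C)[C@H](C1SCCCS1)[C@](O)(C/C=C\C/C=C\CC)C=C | intermediate
30 | C9 aldehyde (formyl on C8; otherwise as 29) | CC(C)(C)OC(=O)CCC[C@H](OC1(C)C)[C@@H](O1)[C@H](O[Si](C)(C)C(C)(C)C)[C@H](C=O)[C@](O)(C/C=C\C/C=C\CC)C=C | intermediate
31 | vinyl chloride | C=CCl | starting material
32 | acyclic 1,6-diene: C12 vinyl carbinol and C9 2-chloroallylic alcohol (C9 epimers), 7-O-TBS, 5,6-acetonide, tert-butyl ester | CC(C)(C)OC(=O)CCC[C@H](OC1(C)C)[C@@H](O1)[C@H](O[Si](C)(C)C(C)(C)C)[C@H](C(O)C(Cl)=C)[C@](O)(C/C=C\C/C=C\CC)C=C | intermediate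
33 | chlorocyclopentene diol: 10-chloro-C10=C11 ring, C9–OH (epimers), C12–OH, 7-O-TBS, 5,6-acetonide, tert-butyl ester | CC(C)(C)OC(=O)CCC[C@H](OC1(C)C)[C@@H](O1)[C@H](O[Si](C)(C)C(C)(C)C)[C@@H]1C(O)C(Cl)=C[C@@]1(O)C/C=C\C/C=C\CC | intermediate
34 | chloroenone: C9 ketone of 33 | CC(C)(C)OC(=O)CCC[C@H](OC1(C)C)[C@@H](O1)[C@H](O[Si](C)(C)C(C)(C)C)[C@@H]1C(=O)C(Cl)=C[C@@]1(O)C/C=C\C/C=C\CC | intermediate
35 | methyl (5S,6R,7R)-5,6,7-trihydroxy-7-{(1S,2R)-4-chloro-2-hydroxy-2-[(2Z,5Z)-octa-2,5-dien-1-yl]-5-oxocyclopent-3-en-1-yl}heptanoate | COC(=O)CCC[C@H](O)[C@@H](O)[C@H](O)[C@@H]1C(=O)C(Cl)=C[C@@]1(O)C/C=C\C/C=C\CC | intermediate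
36 | CNP0277476.1, methyl (5S,6R,7R)-5,6,7-triacetoxy-7-{(1S,2R)-4-chloro-2-hydroxy-2-[(2Z,5Z)-octa-2,5-dien-1-yl]-5-oxocyclopent-3-en-1-yl}heptanoate | COC(=O)CCC[C@H](OC(C)=O)[C@@H](OC(C)=O)[C@H](OC(C)=O)[C@@H]1C(=O)C(Cl)=C[C@@]1(O)C/C=C\C/C=C\CC | target

**Step count**

Total: 24 steps. Longest linear sequence: 21 steps (steps 1–10 and 14–24, from D-xylose); steps 11–13 make the dienyl bromide in a side branch.

**Steps most likely to fail**

1. Step 21 (ring-closing metathesis). The C11 alkylidene may close the seven-membered ring onto C17=C18 instead, the catalyst may load on the chloro-olefin and lose activity, or the skipped diene may isomerise at 65 °C. The fallback sets out from aldehyde 30 and comes back at chloroenone 34. Vinylmagnesium bromide (CH2=CHMgBr, THF, −78 °C) is added to 30 to give the bis-vinyl carbinol F1. The same catalyst at room temperature should then close this 1,6-diene of two monosubstituted olefins quickly to the cyclopentenediol F2. Dess–Martin oxidation gives the cyclopentenone F3, and nucleophilic epoxidation of the electron-poor enone olefin alone (t-BuOOH, DBU) gives the 10,11-epoxy ketone F4. HCl in THF at 0 °C opens the epoxide at C10, and loss of water from the chlorohydrin gives 34.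

2. Step 23 (one-pot methanolysis). Acid may dehydrate the β-hydroxy ketone across C7–C8, the C6 hydroxyl may ketalise the C9 carbonyl, the ester exchange may stall, or the 5-hydroxy ester may lactonise on concentration. The fallback sets out from 34 and comes back at the target 36; it moves the ester exchange to the end, after the hydroxyls are capped. Aqueous HF in MeCN removes silyl ether and acetonide but keeps the tert-butyl ester, giving the triol tert-butyl ester F5. Ac2O/pyridine gives the triacetate tert-butyl ester F6. TFA in CH2Cl2 at 0 °C cleaves the tert-butyl ester to the triacetoxy acid F7, and trimethylsilyldiazomethane in MeOH/toluene methylates it to 36.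

3. Step 17 (lactol methylenation). Ring-opening of the lactol next to the fully substituted C12 may be slow, and the strongly basic ylide may trigger α-ketol rearrangement of the hydroxy aldehyde or attack the ester. The fallback sets out from lactol 27 and comes back at diol 28 by a two-stage Peterson olefination. Me3SiCH2MgCl with CeCl3 (THF, −78 to 0 °C) adds to the lactol to give the β-hydroxysilane F8, and KH in THF then eliminates it to the vinyl group of 28.

**Further compounds**

F1 | step 21 | bis-vinyl carbinol: C9 vinyl carbinol analogue of 32 without chlorine (C9 epimers) | CC(C)(C)OC(=O)CCC[C@H](OC1(C)C)[C@@H](O1)[C@H](O[Si](C)(C)C(C)(C)C)[C@H](C(O)C=C)[C@](O)(C/C=C\C/C=C\CC)C=C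
F2 | step 21 | cyclopentenediol: chlorine-free analogue of 33 (C9 epimers) | CC(C)(C)OC(=O)CCC[C@H](OC1(C)C)[C@@H](O1)[C@H](O[Si](C)(C)C(C)(C)C)[C@@H]1C(O)C=C[C@@]1(O)C/C=C\C/C=C\CC
F3 | step 21 | cyclopentenone: chlorine-free analogue of 34 | CC(C)(C)OC(=O)CCC[C@H](OC1(C)C)[C@@H](O1)[C@H](O[Si](C)(C)C(C)(C)C)[C@@H]1C(=O)C=C[C@@]1(O)C/C=C\C/C=C\CC
F4 | step 21 | 10,11-epoxy ketone of F3 (epoxide face unassigned) | CC(C)(C)OC(=O)CCC[C@H](OC1(C)C)[C@@H](O1)[C@H](O[Si](C)(C)C(C)(C)C)[C@@H]1C(=O)C2OC2[C@@]1(O)C/C=C\C/C=C\CC
F5 | step 23 | triol tert-butyl ester: tert-butyl analogue of 35 | CC(C)(C)OC(=O)CCC[C@H](O)[C@@H](O)[C@H](O)[C@@H]1C(=O)C(Cl)=C[C@@]1(O)C/C=C\C/C=C\CC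
F6 | step 23 | triacetate tert-butyl ester: tert-butyl analogue of 36 | CC(C)(C)OC(=O)CCC[C@H](OC(C)=O)[C@@H](OC(C)=O)[C@H](OC(C)=O)[C@@H]1C(=O)C(Cl)=C[C@@]1(O)C/C=C\C/C=C\CC
F7 | step 23 | triacetoxy acid: free C1 acid of 36 | OC(=O)CCC[C@H](OC(C)=O)[C@@H](OC(C)=O)[C@H](OC(C)=O)[C@@H]1C(=O)C(Cl)=C[C@@]1(O)C/C=C\C/C=C\CC
F8 | step 17 | β-hydroxysilane: C11 carbinol bearing CH2SiMe3 (C11 epimers), free C7–OH and C12–OH, otherwise as 28 | CC(C)(C)OC(=O)CCC[C@H](OC1(C)C)[C@@H](O1)[C@H](O)[C@H](C1SCCCS1)[C@](O)(C/C=C\C/C=C\CC)C(O)C[Si](C)(C)C
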